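Slowness is what I see first: in the midnight run X still stands at 38 % after 10.0 h. Flasks epsilon, delta and gamma, each charged with X at 0.14 M and E at 0.126 M, are read at 25 h, 30 h and 40 h.

| setting | midnight | dawn | spring | epsilon | delta | gamma |
|---|---|---|---|---|---|---|
| X | 0.20 M | 0.31 M | 0.14 M | 0.14 M | 0.14 M | 0.14 M |
| E | 0.126 M | 0.126 M | 0.25 M | 0.126 M | 0.126 M | 0.126 M |
| remark | run made earlier | run made earlier | run made earlier |  |  |  |
| time |  |  |  | 25 h | 30 h | 40 h |

| run | time / h | X / % | D / % | L / % | Q / % |
|---|---|---|---|---|---|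
| midnight | 2.00 | 83 | 1 | 17 | 0 |
| midnight | 5.00 | 62 | 6 | 24 | 7 |
| midnight | 10.0 | 38 | 32 | 25 | 12 |
| midnight | 15.0 | 19 | 44 | 22 | 11 |
| midnight | 20.0 | 12 | 57 | 14 | 13 |
| dawn | 1.50 | 87 | 0 | 14 | 1 |
| dawn | 3.00 | 76 | 1 | 17 | 1 |
| dawn | 6.00 | 55 | 18 | 24 | 1 |
| dawn | 10.0 | 34 | 30 | 26 | 8 |
| dawn | 20.0 | 16 | 60 | 24 | 4 |
| spring | 2.00 | 86 | 0 | 12 | 6 |
| spring | 5.00 | 59 | 12 | 15 | 12 |
| spring | 10.0 | 32 | 40 | 14 | 17 |
| spring | 15.0 | 16 | 55 | 9 | 27 |
| spring | 20.0 | 8 | 63 | 2 | 26 |

(each reading ± 2 percentage points)

- percent here means X units held: one D counts as two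
- the numbers in the tables scatter by 2 percentage points (one standard deviation)
- a reading or a percentage of Q counts all its forms, free or not

- which of these there is most of at the end, counted by the X in it, epsilon (Q / L / D / X)
- which of these there is most of at the end, counted by the X in it, delta (Q / L / D / X)
- which of these there is most of at the end, counted by the X in it, gamma (Q / L / D / X)
- the largest of these amounts at the end, in percent of the X charged, epsilon
- the largest of these amounts at the end, in percent of the X charged, delta
- the largest of these amounts at the end, in percent of the X charged, gamma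

Two midnight numbers do not seem to go together: at 20.0 h X is down to 12 %, yet D and Q together hold 70.0 %, not the 88.0 % that the lost X suggests. L, at 14 %, stands in that gap, so I count X plus L as one pool of unfinished material. In midnight that pool reads 63.0 % at 10.0 h and 26.0 % at 20.0 h, which, as a reading with the scatter of those numbers, gives 7.83 h for the pool half-life, the time in which X plus L halves on an apparent first-order reading. I assume that the flasks at 0.14 M keep this clock, and I halve on from midnight's last reading. On that reckoning I estimate the pool at 16.7 % in epsilon, 10.7 % in delta and 4.43 % in gamma, and D and Q share the rest. Midnight's last reading has D at 57 % and Q at 13 %, so I expect D on top; the split itself I do not reckon.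

The forecast names D in each flask, at 66 %, 71 % and 77 %: “D takes the remainder by mass balance, so it dominates”.

The flasks give D each time, at 61.0 %, 65.6 % and 70.8 %.

    X + Q → D (k = 2.66 L mol⁻¹ h⁻¹)
    E + Q ⇌ J, settled at all times (K = 58.0 L mol⁻¹)
    L + Z → Q (k = 1.37 L mol⁻¹ h⁻¹)
    E → Z (k = 1.86 h⁻¹)
    X ⇌ L (K = 1.80, k = 0.0956 h⁻¹)

In epsilon, delta and gamma the pool stands at 18.0 %, 12.4 % and 6.11 %, against my 16.7 %, 10.7 % and 4.43 %, and Q at 21.0 %, 22.0 % and 23.0 %, against the forecast's 18 percent. Delta read at 3.0 d holds a pool of 0.730 %, where halving on from its 30 h state gives 0.301 %. In epsilon, with the other concentrations as charged, free Q has a half-life of 1.9 h by its loss with X to D, shorter than the 8.0 h that L has in delta at 0.373 h by the making of Q. Delta left to 300 h holds Q at 24.0 % and D at 76.0 %.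

The readings are calculated with constants of no real substance, and the scatter is random.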